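(The numbers in the tables stem from a simulated flask with made-up constants; the scatter is artificial.)

I take one constant per run. Two runs are known, and the north-west flask is asked for.

all flasks: starting material 80.0 mM

| run | reagent | time |
|---|---|---|
| south | 240 mM |  |
| west | 120 mM |  |
| north-west | 52.0 mM | 52 s |

- south run (time / s: [target] / mM): 6.5: 14.85; 13: 25.48; 20: 33.95; 26: 39.84; 32: 44.31; 39: 48.19; 46: 51.44; 52: 53.29
- west run (time / s: [target] / mM): 6.5: 6.48; 13: 11.46; 20: 16.09; 26: 19.58; 32: 22.48; 39: 25.38; 46: 27.77; 52: 30.01

(standard deviation of a reading: 0.2 mM)

* reaction order in [reagent] at the outset, round the charge of the south run, defined at two percent of the starting material turned into target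
* target in the north-west run at 52 s, as a share of the starting material charged
* which of these the readings show (the product binds the substrate / the second partner is lost in pairs / the two partners rest in a complex / the substrate is lost by itself / the second partner is lost by itself / nothing beyond the main steps)

- Overall: starting material + reagent -> target.
- Constant volume, constant temperature.
- "The second partner" is reagent.
- An order is taken over about fifteen percent of the charge, up and down.

I replace each curve by its mean. Let S₀ be the starting material charged and P the target at time t. In the west run, ln(S₀/(S₀−P))/t at the last reading is 0.009042 s⁻¹. I call this the mean constant k̄: the pseudo-first-order constant that gives the same target at that time. In the south run, k̄ is 0.02110 s⁻¹.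

The inverses form a ladder of times. The south run has 47.4 s, shorter than its 52 s of readings. The west run has 111 s, so its readings cover about half of that time.

Reagent falls as target forms, so I take as its mean the charge less the target at half of the time. That gives 200 mM in the south run and 100 mM in the west run. The k̄ ratio of 2.33 over a reagent ratio of 2.00 gives a mean order n̄ of 1.23, read over the whole curve and not at the outset.

In the west run, the target at that midpoint is 0.652 of the final target. For the north-west flask, I try the west target scaled by the reagent charge, 13.0 mM. Its mean reagent is then 43.5 mM, so k̄ is 0.003238 s⁻¹, and the top rung is 309 s, slower than the west run. I reckon 12.4 mM, or 15.5%. The trial's error of 0.600 mM shifts the mean reagent by 0.397 mM.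

The forecast gives an outset order of 1.3 and 17.5%, above my share, and holds that the second partner is lost in pairs, saying “reagent is lost in pairs”.

The north-west flask gives 16.2%. The outset order round the south charge is 1.5, and the readings show that the substrate is lost by itself.

    starting material + reagent → target (0.07890 M⁻¹ s⁻¹)
    starting material + 2 reagent → target + reagent (0.2630 M⁻² s⁻¹)
    starting material → decomposed substrate (0.006840 s⁻¹)

As a mean constant, that share is 0.003400 s⁻¹, against my 0.00324 s⁻¹. In the west run, the target reaches half of the charge at 108 s, which makes k̄ 0.006418 s⁻¹, less than the 0.00904 s⁻¹ of its first 52 s.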